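## Retrosynthetic overview

1. The target is unmasked last from a precursor carrying a dimethyl acetal, a dioxolane and a silylethyl ester; its formyl group comes from Vilsmeier formylation of a 2-alkylidene-2,5-dihydrofuran.
2. The dihydrofuran is the only ring and is closed late, by 5-exo-dig cycloisomerisation of a (Z)-enynol made by Sonogashira coupling of a terminal alkyne with a (Z)-iodoalkenol.
3. The alkyne comes from an aldehyde (Ohira–Bestmann) and the carboxylic acid from a nitromethyl group (oxidative Nef reaction).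
4. Key disconnection: the C2–C3 bond, formed with both stereocentres by an organocatalytic intermolecular Michael addition of a γ-acetal aldehyde to a 3-substituted 1-nitro-1,3-diene.
5. The nitrodiene comes from a 2-bromoalkene (Grignard allylation of 2,3-dibromopropene) and a nitroenamine.

Locants C1–C5 below are those of the pentanoic acid chain of the target (C1 = CO2H, C2 and C3 = the two stereocentres).

## Route

Step 1
Reactants: 1 2-(2-bromoethyl)-2-methyl-1,3-dioxolane; 2 2,3-dibromoprop-1-ene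
Product: 4 2-(4-bromopent-4-en-1-yl)-2-methyl-1,3-dioxolane, via alkylmagnesium bromide 3 (not isolated)
Conditions: Mg, THF, 25 °C; then CuI (5 mol%), THF, −10 °C to rt
Reagents that add atoms: none
Why: Copper-catalysed allylic substitution by a Grignard reagent: the primary alkylmagnesium bromide displaces the allylic bromide of 2 (SN2 and SN2′ paths give the same product), while the vinylic bromide and the ketal are inert.

Step 2
Reactants: 4 2-(4-bromopent-4-en-1-yl)-2-methyl-1,3-dioxolane; 5 (E)-N,N-dimethyl-2-nitroethen-1-amine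
Product: 8 2-methyl-2-[(5E)-4-methylidene-6-nitrohex-5-en-1-yl]-1,3-dioxolane, via alkenylmagnesium bromide 6 (not isolated), via magnesium nitronate 7 (not isolated)
Conditions: Mg, THF, 45 °C; then 5, THF, −30 to 0 °C; then 10% aq. AcOH, 0 °C
Reagents that add atoms: none
Why: Severin nitro-olefination (addition–elimination): the alkenyl Grignard reagent adds to the amine-bearing carbon of the push–pull nitroenamine, and protonation of the nitronate expels dimethylamine to give the conjugated (E)-nitrodiene.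

Step 3
Reactants: 9 methyl 4,4-dimethoxybutanoate
Product: 10 4,4-dimethoxybutanal
Conditions: i-Bu2AlH (1.05 equiv), CH2Cl2, −78 °C; aq. KNaC4H4O6
Reagents that add atoms: none
Why: Partial ester reduction: the aluminium hemiacetal formed by one hydride transfer is stable at −78 °C and gives the aldehyde only on work-up, with the acetal untouched.

Step 4
Reactants: 10 4,4-dimethoxybutanal; 8 2-methyl-2-[(5E)-4-methylidene-6-nitrohex-5-en-1-yl]-1,3-dioxolane
Product: 11 (2S,3R)-2-(2,2-dimethoxyethyl)-4-methylidene-7-(2-methyl-1,3-dioxolan-2-yl)-3-(nitromethyl)heptanal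
Conditions: (R)-2-[diphenyl(trimethylsilyloxy)methyl]pyrrolidine (10 mol%), 4-nitrophenol (10 mol%), toluene, 0 °C to rt
Reagents that add atoms: none
Why: Hayashi–Jørgensen enamine Michael addition: the (E)-enamine of 10, shielded on one face by the C(Ph)2OSiMe3 group of the (R)-catalyst, adds 1,4 to the nitroalkene of 8 through the acyclic synclinal transition state, which sets both stereocentres as the syn (2S,3R) pair and leaves the 1,1-disubstituted alkene untouched; the 4-nitrophenol co-catalyst speeds turnover so that a near-equimolar amount of the aldehyde suffices.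

Step 5
Reactants: 11 (2S,3R)-2-(2,2-dimethoxyethyl)-4-methylidene-7-(2-methyl-1,3-dioxolan-2-yl)-3-(nitromethyl)heptanal
Product: 12 2-[(5R,6S)-6-ethynyl-8,8-dimethoxy-4-methylidene-5-(nitromethyl)octyl]-2-methyl-1,3-dioxolane
Conditions: dimethyl (1-diazo-2-oxopropyl)phosphonate, K2CO3, MeOH, 0 °C to rt
Reagents that add atoms: dimethyl (1-diazo-2-oxopropyl)phosphonate, COP(=O)(OC)C(=[N+]=[N-])C(C)=O
Why: Seyferth–Gilbert homologation in the Ohira–Bestmann variant turns the aldehyde into the terminal alkyne under carbonate conditions mild enough to keep the α-stereocentre; the nitronate formed reversibly only undergoes reversible Henry addition.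

Step 6
Reactants: 12 2-[(5R,6S)-6-ethynyl-8,8-dimethoxy-4-methylidene-5-(nitromethyl)octyl]-2-methyl-1,3-dioxolane
Product: 13 (2R,3S)-3-ethynyl-5,5-dimethoxy-2-[5-(2-methyl-1,3-dioxolan-2-yl)pent-1-en-2-yl]pentanoic acid
Conditions: NaNO2 (3 equiv), AcOH (10 equiv), DMSO, 35 °C
Reagents that add atoms: sodium nitrite, [Na+].[O-]N=O
Why: Oxidative Nef-type conversion of a primary nitroalkane into a carboxylic acid (nitrosation to the nitrolic acid, then nitrile oxide, then acid) runs without base, so the new allylic α-stereocentre is not epimerised and acetal and ketal survive.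

Step 7
Reactants: 13 (2R,3S)-3-ethynyl-5,5-dimethoxy-2-[5-(2-methyl-1,3-dioxolan-2-yl)pent-1-en-2-yl]pentanoic acid
Product: 14 2-(trimethylsilyl)ethyl (2R,3S)-3-ethynyl-5,5-dimethoxy-2-[5-(2-methyl-1,3-dioxolan-2-yl)pent-1-en-2-yl]pentanoate
Conditions: Me3SiCH2CH2OH, PPh3, DIAD, THF, 0 °C to rt
Reagents that add atoms: 2-(trimethylsilyl)ethanol, C[Si](C)(C)CCO
Why: Mitsunobu esterification: the carboxylate attacks the alkoxyphosphonium ion of the primary alcohol, so the acyl carbon is never activated and the α-stereocentre is safe; the ester stops the 4-alkynoic acid from lactonising in the metal-catalysed steps that follow.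

Step 8
Reactants: 15 2-methylbut-3-yn-2-ol
Product: 16 4-iodo-2-methylbut-3-yn-2-ol
Conditions: N-iodosuccinimide, AgNO3 (5 mol%), acetone, rt
Reagents that add atoms: N-iodosuccinimide, O=C1CCC(=O)N1I
Why: Silver-catalysed electrophilic iodination of a terminal alkyne via the silver acetylide.

Step 9
Reactants: 16 4-iodo-2-methylbut-3-yn-2-ol
Product: 17 (3Z)-4-iodo-2-methylbut-3-en-2-ol
Conditions: 2-nitrobenzenesulfonohydrazide, Et3N, THF/i-PrOH, rt
Reagents that add atoms: none
Why: Diimide reduction: concerted syn transfer of two hydrogens to the iodoalkyne gives the (Z)-iodoalkene without cleaving the C–I bond.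

Step 10
Reactants: 14 2-(trimethylsilyl)ethyl (2R,3S)-3-ethynyl-5,5-dimethoxy-2-[5-(2-methyl-1,3-dioxolan-2-yl)pent-1-en-2-yl]pentanoate; 17 (3Z)-4-iodo-2-methylbut-3-en-2-ol
Product: 18 2-(trimethylsilyl)ethyl (2R,3S,6Z)-3-(2,2-dimethoxyethyl)-8-hydroxy-8-methyl-2-[5-(2-methyl-1,3-dioxolan-2-yl)pent-1-en-2-yl]non-6-en-4-ynoate
Conditions: PdCl2(PPh3)2 (3 mol%), CuI (6 mol%), Et3N, THF, rt
Reagents that add atoms: none
Why: Sonogashira coupling joins the terminal alkyne to the vinyl iodide with retention of the Z geometry; the free tertiary alcohol and the ester are tolerated.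

Step 11
Reactants: 18 2-(trimethylsilyl)ethyl (2R,3S,6Z)-3-(2,2-dimethoxyethyl)-8-hydroxy-8-methyl-2-[5-(2-methyl-1,3-dioxolan-2-yl)pent-1-en-2-yl]non-6-en-4-ynoate
Product: 19 2-(trimethylsilyl)ethyl (2R,3R)-3-[(Z)-(5,5-dimethylfuran-2(5H)-ylidene)methyl]-5,5-dimethoxy-2-[5-(2-methyl-1,3-dioxolan-2-yl)pent-1-en-2-yl]pentanoate
Conditions: AuCl(PPh3) (2 mol%), AgOTf (2 mol%), THF, rt; Et3N quench
Reagents that add atoms: none
Why: Gold-catalysed 5-exo-dig hydroalkoxylation (cycloisomerisation) of the (Z)-2-en-4-yn-1-ol: anti-oxyauration and protodeauration give the (Z)-alkylidene-2,5-dihydrofuran, the only ring of the target, and the gem-dimethyl carbon blocks aromatisation to a furan (the C3 descriptor changes to R only through CIP priorities).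

Step 12
Reactants: 19 2-(trimethylsilyl)ethyl (2R,3R)-3-[(Z)-(5,5-dimethylfuran-2(5H)-ylidene)methyl]-5,5-dimethoxy-2-[5-(2-methyl-1,3-dioxolan-2-yl)pent-1-en-2-yl]pentanoate
Product: 21 2-(trimethylsilyl)ethyl (2R,3S)-3-[(1E)-1-(5,5-dimethylfuran-2(5H)-ylidene)-2-oxoethyl]-5,5-dimethoxy-2-[5-(2-methyl-1,3-dioxolan-2-yl)pent-1-en-2-yl]pentanoate, via iminium chloride 20 (not isolated)
Conditions: [Me2N=CHCl]Cl (1.3 equiv), 2,6-lutidine, CH2Cl2, −20 to 0 °C; then aq. NaHCO3
Reagents that add atoms: (chloromethylene)dimethyliminium chloride, C[N+](C)=CCl.[Cl-]; water, O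
Why: Vilsmeier–Haack formylation of an enol ether: the exocyclic enol ether carbon attacks the chloroiminium salt, proton loss gives the push–pull iminium salt, and bicarbonate hydrolysis gives the β-alkoxy enal as the E isomer (formyl anti to the ring oxygen, which is also the thermodynamically preferred geometry).

Step 13
Reactants: 21 2-(trimethylsilyl)ethyl (2R,3S)-3-[(1E)-1-(5,5-dimethylfuran-2(5H)-ylidene)-2-oxoethyl]-5,5-dimethoxy-2-[5-(2-methyl-1,3-dioxolan-2-yl)pent-1-en-2-yl]pentanoate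
Product: 22 (2R,3S)-3-[(1E)-1-(5,5-dimethylfuran-2(5H)-ylidene)-2-oxoethyl]-5,5-dimethoxy-2-[5-(2-methyl-1,3-dioxolan-2-yl)pent-1-en-2-yl]pentanoic acid
Conditions: Bu4NF, THF, 0 °C to rt; then AcOH
Reagents that add atoms: none
Why: Fluoride-induced fragmentation of the 2-(trimethylsilyl)ethyl ester (β-elimination to ethene and Me3SiF) frees the acid without touching acetal, ketal, vinylogous ester or the α-stereocentre.

Step 14
Reactants: 22 (2R,3S)-3-[(1E)-1-(5,5-dimethylfuran-2(5H)-ylidene)-2-oxoethyl]-5,5-dimethoxy-2-[5-(2-methyl-1,3-dioxolan-2-yl)pent-1-en-2-yl]pentanoic acid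
Product: 23 (2R,3S)-3-[(1E)-1-(5,5-dimethylfuran-2(5H)-ylidene)-2-oxoethyl]-5-oxo-2-(6-oxohept-1-en-2-yl)pentanoic acid
Conditions: AcOH/THF/H2O 3:1:1, 40 °C
Reagents that add atoms: water, O
Why: Acid-catalysed hydrolysis of the dimethyl acetal and the dioxolane in a water-rich weak-acid medium unmasks aldehyde and ketone without Prins-type cyclisation onto the alkene, while the vinylogous ester (the ring-closed thermodynamic form) and both stereocentres are not touched.

## Compound list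

1 | 2-(2-bromoethyl)-2-methyl-1,3-dioxolane | CC1(CCBr)OCCO1 | starting material
2 | 2,3-dibromoprop-1-ene | C=C(Br)CBr | starting material
3 | [2-(2-methyl-1,3-dioxolan-2-yl)ethyl]magnesium bromide (formed in the flask) | CC1(CC[Mg]Br)OCCO1 | intermediate
4 | 2-(4-bromopent-4-en-1-yl)-2-methyl-1,3-dioxolane | C=C(Br)CCCC1(C)OCCO1 | intermediate
5 | (E)-N,N-dimethyl-2-nitroethen-1-amine | CN(C)/C=C/[N+](=O)[O-] | starting material
6 | [5-(2-methyl-1,3-dioxolan-2-yl)pent-1-en-2-yl]magnesium bromide (formed in the flask) | C=C([Mg]Br)CCCC1(C)OCCO1 | intermediate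
7 | bromomagnesium nitronate of 2-[5-(dimethylamino)-4-methylidene-6-nitrohexyl]-2-methyl-1,3-dioxolane (racemic, formed in the flask) | CN(C)C(C=[N+]([O-])[O-])C(=C)CCCC1(C)OCCO1.[Mg+2].[Br-] | intermediate
8 | 2-methyl-2-[(5E)-4-methylidene-6-nitrohex-5-en-1-yl]-1,3-dioxolane | C=C(CCCC1(C)OCCO1)/C=C/[N+](=O)[O-] | intermediate
9 | methyl 4,4-dimethoxybutanoate | COC(=O)CCC(OC)OC | starting material
10 | 4,4-dimethoxybutanal | COC(CCC=O)OC | intermediate
11 | (2S,3R)-2-(2,2-dimethoxyethyl)-4-methylidene-7-(2-methyl-1,3-dioxolan-2-yl)-3-(nitromethyl)heptanal | C=C(CCCC1(C)OCCO1)[C@H](C[N+](=O)[O-])[C@H](CC(OC)OC)C=O | intermediate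
12 | 2-[(5R,6S)-6-ethynyl-8,8-dimethoxy-4-methylidene-5-(nitromethyl)octyl]-2-methyl-1,3-dioxolane | C=C(CCCC1(C)OCCO1)[C@H](C[N+](=O)[O-])[C@H](CC(OC)OC)C#C | intermediate
13 | (2R,3S)-3-ethynyl-5,5-dimethoxy-2-[5-(2-methyl-1,3-dioxolan-2-yl)pent-1-en-2-yl]pentanoic acid | C=C(CCCC1(C)OCCO1)[C@H](C(=O)O)[C@H](CC(OC)OC)C#C | intermediate
14 | 2-(trimethylsilyl)ethyl (2R,3S)-3-ethynyl-5,5-dimethoxy-2-[5-(2-methyl-1,3-dioxolan-2-yl)pent-1-en-2-yl]pentanoate | C=C(CCCC1(C)OCCO1)[C@H](C(=O)OCC[Si](C)(C)C)[C@H](CC(OC)OC)C#C | intermediate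
15 | 2-methylbut-3-yn-2-ol | CC(C)(O)C#C | starting material
16 | 4-iodo-2-methylbut-3-yn-2-ol | CC(C)(O)C#CI | intermediate
17 | (3Z)-4-iodo-2-methylbut-3-en-2-ol | CC(C)(O)/C=C\I | intermediate
18 | 2-(trimethylsilyl)ethyl (2R,3S,6Z)-3-(2,2-dimethoxyethyl)-8-hydroxy-8-methyl-2-[5-(2-methyl-1,3-dioxolan-2-yl)pent-1-en-2-yl]non-6-en-4-ynoate | C=C(CCCC1(C)OCCO1)[C@H](C(=O)OCC[Si](C)(C)C)[C@H](CC(OC)OC)C#C/C=C\C(C)(C)O | intermediate
19 | 2-(trimethylsilyl)ethyl (2R,3R)-3-[(Z)-(5,5-dimethylfuran-2(5H)-ylidene)methyl]-5,5-dimethoxy-2-[5-(2-methyl-1,3-dioxolan-2-yl)pent-1-en-2-yl]pentanoate | C=C(CCCC1(C)OCCO1)[C@H](C(=O)OCC[Si](C)(C)C)[C@H](CC(OC)OC)/C=C1/C=CC(C)(C)O1 | intermediate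
20 | N,N-dimethyliminium chloride of aldehyde 21 (CH=NMe2+ in place of CH=O, formed in the flask) | C=C(CCCC1(C)OCCO1)[C@H](C(=O)OCC[Si](C)(C)C)[C@H](CC(OC)OC)/C(C=[N+](C)C)=C1/C=CC(C)(C)O1.[Cl-] | intermediate
21 | 2-(trimethylsilyl)ethyl (2R,3S)-3-[(1E)-1-(5,5-dimethylfuran-2(5H)-ylidene)-2-oxoethyl]-5,5-dimethoxy-2-[5-(2-methyl-1,3-dioxolan-2-yl)pent-1-en-2-yl]pentanoate | C=C(CCCC1(C)OCCO1)[C@H](C(=O)OCC[Si](C)(C)C)[C@H](CC(OC)OC)/C(C=O)=C1/C=CC(C)(C)O1 | intermediate
22 | (2R,3S)-3-[(1E)-1-(5,5-dimethylfuran-2(5H)-ylidene)-2-oxoethyl]-5,5-dimethoxy-2-[5-(2-methyl-1,3-dioxolan-2-yl)pent-1-en-2-yl]pentanoic acid | C=C(CCCC1(C)OCCO1)[C@H](C(=O)O)[C@H](CC(OC)OC)/C(C=O)=C1/C=CC(C)(C)O1 | intermediate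
23 | (2R,3S)-3-[(1E)-1-(5,5-dimethylfuran-2(5H)-ylidene)-2-oxoethyl]-5-oxo-2-(6-oxohept-1-en-2-yl)pentanoic acid | C=C(CCCC(C)=O)[C@H](C(=O)O)[C@H](CC=O)/C(C=O)=C1/C=CC(C)(C)O1 | target

## Step count and weak points

Total step count: 14. Longest linear sequence: 11 steps (steps 1, 2, 4, 5, 6, 7, 10, 11, 12, 13, 14, from 1).

The three steps most likely to fail:

Risk 1, step 2 (nitro-olefination). The alkenyl Grignard reagent may attack the nitro group, and the terminal nitrodiene can oligomerise. The fallback sets out from bromoalkene 4 and comes back at nitrodiene 8. Grignard reagent 6 is quenched with DMF (THF, 0 °C; aq. AcOH) to give 2-methylidene-5-(2-methyl-1,3-dioxolan-2-yl)pentanal F1. A Henry addition of nitromethane to the aldehyde carbon (KOt-Bu cat., THF/t-BuOH, 0 °C) gives 3-methylidene-6-(2-methyl-1,3-dioxolan-2-yl)-1-nitrohexan-2-ol F2. Dehydration with MsCl and Et3N (CH2Cl2, 0 °C) then gives 8.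

Risk 2, step 6 (nitromethyl to carboxylic acid). Nitrous acid may attack the 1,1-disubstituted alkene, or the reaction may stall at the nitrolic acid. The fallback sets out from 12 and comes back at 13. A reductive McMurry-type Nef reaction (TiCl3, NH4OAc buffer, THF/H2O, rt) gives (2R,3S)-3-ethynyl-5,5-dimethoxy-2-[5-(2-methyl-1,3-dioxolan-2-yl)pent-1-en-2-yl]pentanal F3. This is oxidised at once under Pinnick conditions (NaClO2, NaH2PO4, 2-methylbut-2-ene, t-BuOH/H2O) to acid 13.

Risk 3, step 12 (Vilsmeier formylation). The acid-labile dienyl ether 19 may hydrolyse, and the chloroiminium salt may attack the acetal or ketal. The fallback sets out from enynol 18, bypasses 19 and comes back at 21. Iodocyclisation (I2, NaHCO3, MeCN, 0 °C; 5-exo-dig, anti addition) gives 2-(trimethylsilyl)ethyl (2R,3S)-3-[(E)-(5,5-dimethylfuran-2(5H)-ylidene)iodomethyl]-5,5-dimethoxy-2-[5-(2-methyl-1,3-dioxolan-2-yl)pent-1-en-2-yl]pentanoate F4. Formylation with a zerovalent palladium catalyst (Pd(PPh3)4, CO 1 atm, Bu3SnH added slowly, THF, 50 °C) replaces iodine by CHO with retention and gives 21.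

Further compounds

F1 | step 2 | 2-methylidene-5-(2-methyl-1,3-dioxolan-2-yl)pentanal | C=C(C=O)CCCC1(C)OCCO1
F2 | step 2 | 3-methylidene-6-(2-methyl-1,3-dioxolan-2-yl)-1-nitrohexan-2-ol (racemic) | C=C(C(O)C[N+](=O)[O-])CCCC1(C)OCCO1
F3 | step 6 | (2R,3S)-3-ethynyl-5,5-dimethoxy-2-[5-(2-methyl-1,3-dioxolan-2-yl)pent-1-en-2-yl]pentanal | C=C(CCCC1(C)OCCO1)[C@H](C=O)[C@H](CC(OC)OC)C#C
F4 | step 12 | 2-(trimethylsilyl)ethyl (2R,3S)-3-[(E)-(5,5-dimethylfuran-2(5H)-ylidene)iodomethyl]-5,5-dimethoxy-2-[5-(2-methyl-1,3-dioxolan-2-yl)pent-1-en-2-yl]pentanoate | C=C(CCCC1(C)OCCO1)[C@H](C(=O)OCC[Si](C)(C)C)[C@H](CC(OC)OC)/C(I)=C1/C=CC(C)(C)O1
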